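About 79.4 % of the Q lost by 50.0 min stands as D in the earlier runs. I carry this figure, the D share, meaning D formed per Q lost (the selectivity), so D is the share times the Q lost.

| flask | Q | G | remark | time |
|---|---|---|---|---|
| Sunday's | 0.10 M | 0.070 M | run made earlier |  |
| Thursday's | 0.050 M | 0.070 M | run made earlier |  |
| Saturday's | 0.075 M | 0.070 M | run made earlier |  |
| birch | 0.10 M | 0.0700 M | everything together at the start | 80 min |
| oak | 0.10 M (fed, over 50 min) | 0.0700 M | all else is in the flask from the start; the feed brings no volume worth counting | 80 min |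
| elm | 0.10 M | 0.0700 M (fed, over 50 min) | all else is in the flask from the start; the feed brings no volume worth counting | 80 min |

- Sunday's (time / min: D / %, Q / %): 4.00: 4.2, 93.5; 12.0: 10.4, 86.9; 20.0: 15.4, 77.1; 30.0: 22.5, 71.0; 50.0: 31.9, 59.7
- Thursday's (time / min: D / %, Q / %): 10.0: 9.2, 87.1; 20.0: 16.3, 76.3; 30.0: 25.0, 68.3; 40.0: 31.5, 61.6; 50.0: 34.3, 54.4
- Saturday's (time / min: D / %, Q / %): 4.00: 7.7, 93.9; 8.00: 9.1, 89.9; 15.0: 12.8, 83.7; 25.0: 19.8, 74.5; 50.0: 34.9, 58.3

(scatter of a reading: 1 percentage point)

- a species is counted by the Q in it: one Z counts as two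
- what was read earlier has a scatter of 1 percentage point, one standard deviation
- candidate steps: Q <-> X; X <-> E; G + X -> D; G + E -> Dx; Q + E -> Z; E -> J

* the flask that comes out highest in amount of D, in percent of the Q charged, or "all alike" when all lie within 1.5 percentage points (birch / oak / elm / all alike)
* D at the end, in percent of the Q charged, birch
* D at the end, in percent of the Q charged, oak
* D at the end, in percent of the Q charged, elm

That leaves the Q lost to reckon. Over 50.0 min Q falls at 0.0103 min⁻¹ in Sunday's run and 0.0122 min⁻¹ in Thursday's, which has half the Q against the same G. The loss is therefore near first order in Q, but it runs faster in Thursday's than in Sunday's, where G stands lower against Q. Birch is Sunday's recipe, so I carry that rate on to 80 min: 56.2 % of Q lost, and D 44.6 %. Oak is fed over 50 min, and with the same first-order constant on whatever has arrived I reckon that it loses 42.7 %, which gives D 33.9 %. Elm doses its G, so I place it below birch, near oak.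

The forecast says 44 % for birch, 36 % for oak and 35 % for elm, with birch highest, holding that “the Q loss is first order”.

The flasks give 39.8 % in birch, 32.6 % in oak and 33.6 % in elm, so birch is highest.

    Q ⇌ X (K = 0.0140, k = 5.20 × 10⁻⁴ s⁻¹)
    X ⇌ E (K = 0.530, k = 1.30 s⁻¹)
    G + X → D (k = 0.310 M⁻¹ s⁻¹)
    G + E → Dx (k = 0.140 M⁻¹ s⁻¹)
    Q + E → Z (k = 9.00 × 10⁻⁴ M⁻¹ s⁻¹)
    E → J (k = 5.20 × 10⁻⁴ s⁻¹)

Birch keeps 49 % of its Q at 80.0 min, and the share then gives 40.5 % D against 39.8 % found. Oak keeps 58 % at 80.0 min, so the share gives 33.3 % against 32.6 % found. Birch and oak therefore part by Q lost, and birch's lead over oak of 7.1 percentage points comes from the two ways back acting together. Removing the way back from X to Q, which is a part of the story, leaves 1.4 points, and removing the way back from E to X leaves 0.031 points.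

The runs come from a simulation from invented constants, noise included.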